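**Plan**

- Retrosynthetic cuts: (i) the phenol O–benzyl bond; (ii) the C3–C4 bond of the oxolane, with both methyl groups read as former vinyl CH2 termini, which opens the ring to the bis(1-arylallyl) ether 10; (iii) the O1–C5 bond, which gives alkoxide 3 and the cinnamyl-type carbonate 7.
- Enabling feature: C3 and C4 are adjacent CH(CH3) carbons, each β to O1 and next to a benzylic carbon (C2, C5). C3–C4 is therefore the 5-exo bond of a 3-oxahex-5-enyl radical, and a 1,6-diene is its precursor. Either vinyl group may take up the hydrogen atom; both channels give the same oxolane.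
- Forward order: two aryl fragments (2 and 3 steps) are joined at O1–C5 by iridium-catalysed allylic etherification; the only ring, the oxolane, is closed at C3–C4 by a hydrogen-atom-transfer radical cyclisation; debenzylation ends the route.
- Stereochemistry: C2 (S) from enzymatic resolution of 2; C5 (R) from the chiral iridium catalyst; C3 (S) and C4 (R) from the chair transition state of the ring closure, relayed from C2 and C5.

Key step: step 7

Remark: the target is read as (2S,3S,4R,5R), with the aryl groups cis to each other and the methyl groups cis to each other and trans to the aryl groups. Oxolane numbering O1, C2 (3,4-dimethoxyphenyl), C3, C4, C5 (4-hydroxy-3,5-dimethoxyphenyl) is used throughout. L is O,O'-(1,1'-binaphthalene-2,2'-diyl) N,N-bis(1-phenylethyl)phosphoramidite; its enantiomer is chosen from the known facial preference of this catalyst family so that step 6 gives the (R) centre.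

**Route**

Step 1
Reactants: 1 3,4-dimethoxybenzaldehyde
Product: 2 rac-1-(3,4-dimethoxyphenyl)prop-2-en-1-ol
Conditions: CH2=CHMgBr, THF, 0 °C; aq. NH4Cl
Reagents that add atoms: vinylmagnesium bromide, C=C[Mg]Br
Why: Grignard 1,2-addition to the aldehyde should give the allylic alcohol; the new centre is left racemic because it is resolved in step 2.

Step 2
Reactants: 2 rac-1-(3,4-dimethoxyphenyl)prop-2-en-1-ol
Product: 3 (S)-1-(3,4-dimethoxyphenyl)prop-2-en-1-ol
Conditions: immobilised Candida antarctica lipase B, vinyl acetate, t-BuOMe, 30 °C, stopped just past half conversion; chromatography on Et3N-deactivated silica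
Reagents that add atoms: none
Why: Lipase-catalysed kinetic resolution by transesterification should acetylate the (R)-alcohol, whose large aryl and medium vinyl groups fit the enzyme pockets, and leave (S)-3, which becomes C2 of the target.

Step 3
Reactants: 4 sinapic acid
Product: 5 benzyl (E)-3-(4-benzyloxy-3,5-dimethoxyphenyl)prop-2-enoate
Conditions: BnBr, K2CO3, DMF, 60 °C
Reagents that add atoms: benzyl bromide, BrCc1ccccc1
Why: Williamson O-alkylation of the carboxylate and the phenoxide in one operation protects the phenol as a benzyl ether and turns the acid into a reducible ester.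

Step 4
Reactants: 5 benzyl (E)-3-(4-benzyloxy-3,5-dimethoxyphenyl)prop-2-enoate
Product: 6 (E)-3-(4-benzyloxy-3,5-dimethoxyphenyl)prop-2-en-1-ol
Conditions: i-Bu2AlH, CH2Cl2, −78 to 0 °C; aq. potassium sodium tartrate
Reagents that add atoms: none
Why: Aluminium hydride reduction of the conjugated ester should proceed in the 1,2 sense to the (E)-allylic alcohol without touching the alkene or the aryl benzyl ether.

Step 5
Reactants: 6 (E)-3-(4-benzyloxy-3,5-dimethoxyphenyl)prop-2-en-1-ol
Product: 7 tert-butyl (E)-3-(4-benzyloxy-3,5-dimethoxyphenyl)prop-2-en-1-yl carbonate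
Conditions: Boc2O, Bu4NHSO4 (cat.), 30 % aq. NaOH, CH2Cl2, 0 °C to rt
Reagents that add atoms: di-tert-butyl dicarbonate, CC(C)(C)OC(=O)OC(=O)OC(C)(C)C
Why: Phase-transfer O-acylation should give the tert-butyl carbonate, chosen because the tert-butoxide it releases in step 6 does not compete as a nucleophile.

Step 6
Reactants: 3 (S)-1-(3,4-dimethoxyphenyl)prop-2-en-1-ol; 7 tert-butyl (E)-3-(4-benzyloxy-3,5-dimethoxyphenyl)prop-2-en-1-yl carbonate
Product: 10 (R)-1-(4-benzyloxy-3,5-dimethoxyphenyl)prop-2-en-1-yl (S)-1-(3,4-dimethoxyphenyl)prop-2-en-1-yl ether, via lithium alkoxide 8 (not isolated), via copper alkoxide 9 (not isolated)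
Conditions: 3, n-BuLi, THF, 0 °C; CuI, rt; then 7, [Ir(cod)Cl]2 (2 mol %), L (4 mol %), THF, rt
Reagents that add atoms: none
Why: In this iridium-catalysed asymmetric allylic etherification the allyliridium intermediate from 7 should be attacked by the monovalent copper alkoxide at the aryl-bearing terminus (branched selectivity), with ligand L fixing the new C5 centre as (R) under catalyst control, while the (S) centre of 3 is untouched because its C–O bond is not broken.

Step 7
Reactants: 10 (R)-1-(4-benzyloxy-3,5-dimethoxyphenyl)prop-2-en-1-yl (S)-1-(3,4-dimethoxyphenyl)prop-2-en-1-yl ether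
Product: 15 (2S,3S,4R,5R)-5-(4-benzyloxy-3,5-dimethoxyphenyl)-2-(3,4-dimethoxyphenyl)-3,4-dimethyloxolane, via C3 secondary radical 11 (not isolated), via C4 secondary radical 12 (not isolated), via C4-methylene primary radical 13 (not isolated), via C3-methylene primary radical 14 (not isolated)
Conditions: Mn(dpm)3 (10 mol %; dpm = 2,2,6,6-tetramethylheptane-3,5-dionate), PhSiH3 (slow addition), t-BuOOH, i-PrOH (0.01 M), argon, rt
Reagents that add atoms: none
Why: The manganese hydride formed from Mn(dpm)3 and PhSiH3 should transfer a hydrogen atom to the terminal CH2 of either vinyl group of 10 (Markovnikov MHAT) to give secondary radical 11 or 12, which adds to the internal carbon of the other vinyl group, forming the C3–C4 bond and the oxolane, and the primary radical 13 or 14 is quenched by a second hydrogen-atom transfer, so both channels converge on 15 and both methyl groups arise from vinyl termini. The closest known reaction type is the MHAT-initiated hydrogenative cyclisation of 1,6-dienes, with the tin-hydride cyclisation of 3-oxahex-5-enyl radicals as the classical analogue. The ring closes in the 5-exo-trig mode, favoured over 6-endo by orbital overlap and accelerated by the short C–O bonds of the ether tether. C3 and C4 are set by the chair-like transition state of hexenyl radical closure: the (S,R) configuration of 10 lets both aryl groups (C2, C5) sit pseudo-equatorial, the methyl on the radical carbon then lies pseudo-equatorial and anti to its neighbouring aryl group, and the acceptor CH2 stays in the chair, which gives the 2,3-trans, 3,4-cis, 4,5-trans array, that is (3S,4R). The step needs ring closure to outrun the second hydrogen-atom transfer and any hydride-mediated isomerisation of the allyl ethers, which the fast closure of the 3-oxa radical, high dilution and slow silane addition should secure, and it needs chair over boat, which the two pseudo-equatorial aryl groups reinforce from both ends of the tether.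

Step 8
Reactants: 15 (2S,3S,4R,5R)-5-(4-benzyloxy-3,5-dimethoxyphenyl)-2-(3,4-dimethoxyphenyl)-3,4-dimethyloxolane
Product: 16 (2S,3S,4R,5R)-2-(3,4-dimethoxyphenyl)-5-(4-hydroxy-3,5-dimethoxyphenyl)-3,4-dimethyloxolane
Conditions: H2 (1 atm), Pd/C (10 %), EtOAc, rt, stopped at full conversion of 15
Reagents that add atoms: none
Why: Catalytic hydrogenolysis should cleave the phenolic O–CH2Ph bond much faster than the two secondary ring C–O bonds, so short exposure in a non-acidic solvent should free the phenol and leave the oxolane and its four stereocentres intact.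

**Compound list**

1 | 3,4-dimethoxybenzaldehyde (veratraldehyde) | COc1ccc(C=O)cc1OC | starting material
2 | rac-1-(3,4-dimethoxyphenyl)prop-2-en-1-ol | COc1ccc(C(O)C=C)cc1OC | intermediate
3 | (S)-1-(3,4-dimethoxyphenyl)prop-2-en-1-ol | COc1ccc([C@@H](O)C=C)cc1OC | intermediate
4 | sinapic acid, (E)-3-(4-hydroxy-3,5-dimethoxyphenyl)prop-2-enoic acid | COc1cc(/C=C/C(=O)O)cc(OC)c1O | starting material
5 | benzyl (E)-3-(4-benzyloxy-3,5-dimethoxyphenyl)prop-2-enoate | COc1cc(/C=C/C(=O)OCc2ccccc2)cc(OC)c1OCc1ccccc1 | intermediate
6 | (E)-3-(4-benzyloxy-3,5-dimethoxyphenyl)prop-2-en-1-ol | COc1cc(/C=C/CO)cc(OC)c1OCc1ccccc1 | intermediate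
7 | tert-butyl (E)-3-(4-benzyloxy-3,5-dimethoxyphenyl)prop-2-en-1-yl carbonate | COc1cc(/C=C/COC(=O)OC(C)(C)C)cc(OC)c1OCc1ccccc1 | intermediate
8 | lithium (S)-1-(3,4-dimethoxyphenyl)prop-2-en-1-olate | COc1ccc([C@@H]([O-])C=C)cc1OC.[Li+] | intermediate
9 | monovalent copper (S)-1-(3,4-dimethoxyphenyl)prop-2-en-1-olate | COc1ccc([C@@H](O[Cu])C=C)cc1OC | intermediate
10 | (R)-1-(4-benzyloxy-3,5-dimethoxyphenyl)prop-2-en-1-yl (S)-1-(3,4-dimethoxyphenyl)prop-2-en-1-yl ether | COc1ccc([C@@H](O[C@@H](c2cc(OC)c(OCc3ccccc3)c(OC)c2)C=C)C=C)cc1OC | intermediate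
11 | open-chain secondary radical at C3 (hydrogen atom added to the vinyl group on the C2 side of 10) | COc1ccc([C@@H](O[C@@H](c2cc(OC)c(OCc3ccccc3)c(OC)c2)C=C)[CH]C)cc1OC | intermediate
12 | open-chain secondary radical at C4 (hydrogen atom added to the vinyl group on the C5 side of 10) | COc1ccc([C@@H](O[C@@H](c2cc(OC)c(OCc3ccccc3)c(OC)c2)[CH]C)C=C)cc1OC | intermediate
13 | cyclised primary radical, CH2 radical on C4, ring configuration as in 15 | COc1ccc([C@H]2O[C@@H](c3cc(OC)c(OCc4ccccc4)c(OC)c3)[C@H]([CH2])[C@@H]2C)cc1OC | intermediate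
14 | cyclised primary radical, CH2 radical on C3, ring configuration as in 15 | COc1ccc([C@H]2O[C@@H](c3cc(OC)c(OCc4ccccc4)c(OC)c3)[C@H](C)[C@@H]2[CH2])cc1OC | intermediate
15 | (2S,3S,4R,5R)-5-(4-benzyloxy-3,5-dimethoxyphenyl)-2-(3,4-dimethoxyphenyl)-3,4-dimethyloxolane | COc1ccc([C@H]2O[C@@H](c3cc(OC)c(OCc4ccccc4)c(OC)c3)[C@H](C)[C@@H]2C)cc1OC | intermediate
16 | (2S,3S,4R,5R)-2-(3,4-dimethoxyphenyl)-5-(4-hydroxy-3,5-dimethoxyphenyl)-3,4-dimethyloxolane, equivalently 4-[(2R,3R,4S,5S)-5-(3,4-dimethoxyphenyl)-3,4-dimethyloxolan-2-yl]-2,6-dimethoxyphenol | COc1ccc([C@H]2O[C@@H](c3cc(OC)c(O)c(OC)c3)[C@H](C)[C@@H]2C)cc1OC | target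

**Count and risks**

Total steps: 8. Longest linear sequence: 6 steps (4 → 5 → 6 → 7 → 10 → 15 → 16, steps 3 to 8).

Steps most likely to fail:

1. Step 7. The open-chain radical may be reduced by a second hydrogen-atom transfer before it closes (net hydrogenation of both vinyl groups), the metal hydride may move a vinyl double bond into conjugation to give an enol ether, or the chair preference may be too small for useful diastereocontrol. The fallback sets out from 10 and comes back at 15, and replaces the metal hydride by a thiol-mediated radical chain followed by reductive desulfurisation. Diene 10 is heated with PhSH and AIBN in benzene at 80 °C. The phenylthiyl radical adds reversibly to the terminal carbon of either vinyl group to give the open-chain C3 radical F1 or the open-chain C4 radical F2. Each closes 5-exo through the same chair to the cyclised primary radical F3 or the cyclised primary radical F4. Hydrogen transfer from the thiol then gives the regioisomeric sulfides, the 3-(phenylsulfanylmethyl)oxolane F5 and the 4-(phenylsulfanylmethyl)oxolane F6. The mixture is desulfurised with nickel boride made from NiCl2·6H2O and NaBH4 (MeOH–THF, 0 °C); both sulfides should give 15. No metal hydride is present during ring closure, and the hydrogen-donor concentration is set by the amount of thiol.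

2. Step 6. The hindered secondary alkoxide may attack the allyliridium intermediate too slowly, so that linear ether formation or elimination takes over, or the electron-rich partner 3 may lose configuration by reversible ionisation. The fallback sets out from 7 and racemic 2 and comes back at 10; the union is reversed so that the O1–C2 bond is formed and the catalyst sets C2.
   - Carbonate 7 is treated with Et3SiOK, [Ir(cod)Cl]2 and L (same enantiomer as in step 6) in CH2Cl2 to give the (R)-triethylsilyl ether F7, and Bu4NF in THF frees (R)-1-(4-benzyloxy-3,5-dimethoxyphenyl)prop-2-en-1-ol F8.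
   - Racemic 2 is isomerised with dilute aqueous H2SO4 in dioxane (acid-catalysed 1,3-transposition into conjugation) to (E)-3-(3,4-dimethoxyphenyl)prop-2-en-1-ol F9, which Boc2O under the conditions of step 5 converts into tert-butyl (E)-3-(3,4-dimethoxyphenyl)prop-2-en-1-yl carbonate F10.
   - F8 is deprotonated with n-BuLi to the lithium alkoxide F11, transmetalated with CuI to the monovalent copper alkoxide F12, and coupled with F10 using [Ir(cod)Cl]2 and the enantiomer of L to give 10.
   - In this pairing the alkoxide carries the less ionisable aryl group, and the more electron-rich cinnamyl system is the electrophile.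

3. Step 2. The enzyme may discriminate poorly between the enantiomers, or acylate the hindered benzylic vinyl carbinol too slowly, so that 3 is not reached in high enantiomeric purity at useful conversion. The fallback sets out from racemic 2 and comes back at 3, and replaces resolution by asymmetric catalysis. Racemic 2 is converted through F9 into F10 as described above. F10 is treated with Et3SiOK, [Ir(cod)Cl]2 and the enantiomer of L in CH2Cl2 to give the (S)-triethylsilyl ether F13 (branched-selective allylic substitution with a silanolate as hydroxide surrogate), and Bu4NF in THF gives 3.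

**Further compounds**

F1 | step 7 | open-chain secondary radical at C3 after phenylthiyl addition to the vinyl group on the C2 side of 10 | COc1ccc([C@@H](O[C@@H](c2cc(OC)c(OCc3ccccc3)c(OC)c2)C=C)[CH]CSc4ccccc4)cc1OC
F2 | step 7 | open-chain secondary radical at C4 after phenylthiyl addition to the vinyl group on the C5 side of 10 | COc1ccc([C@@H](O[C@@H](c2cc(OC)c(OCc3ccccc3)c(OC)c2)[CH]CSc4ccccc4)C=C)cc1OC
F3 | step 7 | cyclised primary radical, CH2 radical on C4 and phenylsulfanylmethyl on C3 | COc1ccc([C@H]2O[C@@H](c3cc(OC)c(OCc4ccccc4)c(OC)c3)[C@H]([CH2])[C@@H]2CSc5ccccc5)cc1OC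
F4 | step 7 | cyclised primary radical, CH2 radical on C3 and phenylsulfanylmethyl on C4 | COc1ccc([C@H]2O[C@@H](c3cc(OC)c(OCc4ccccc4)c(OC)c3)[C@H](CSc5ccccc5)[C@@H]2[CH2])cc1OC
F5 | step 7 | (2S,3S,4R,5R)-5-(4-benzyloxy-3,5-dimethoxyphenyl)-2-(3,4-dimethoxyphenyl)-4-methyl-3-(phenylsulfanylmethyl)oxolane | COc1ccc([C@H]2O[C@@H](c3cc(OC)c(OCc4ccccc4)c(OC)c3)[C@H](C)[C@@H]2CSc5ccccc5)cc1OC
F6 | step 7 | (2S,3S,4R,5R)-5-(4-benzyloxy-3,5-dimethoxyphenyl)-2-(3,4-dimethoxyphenyl)-3-methyl-4-(phenylsulfanylmethyl)oxolane | COc1ccc([C@H]2O[C@@H](c3cc(OC)c(OCc4ccccc4)c(OC)c3)[C@H](CSc5ccccc5)[C@@H]2C)cc1OC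
F7 | step 6 | (R)-[1-(4-benzyloxy-3,5-dimethoxyphenyl)prop-2-en-1-yloxy]triethylsilane | COc1cc([C@H](O[Si](CC)(CC)CC)C=C)cc(OC)c1OCc1ccccc1
F8 | step 6 | (R)-1-(4-benzyloxy-3,5-dimethoxyphenyl)prop-2-en-1-ol | COc1cc([C@H](O)C=C)cc(OC)c1OCc1ccccc1
F9 | step 6 | (E)-3-(3,4-dimethoxyphenyl)prop-2-en-1-ol | COc1ccc(/C=C/CO)cc1OC
F10 | step 6 | tert-butyl (E)-3-(3,4-dimethoxyphenyl)prop-2-en-1-yl carbonate | COc1ccc(/C=C/COC(=O)OC(C)(C)C)cc1OC
F11 | step 6 | lithium (R)-1-(4-benzyloxy-3,5-dimethoxyphenyl)prop-2-en-1-olate | COc1cc([C@H]([O-])C=C)cc(OC)c1OCc1ccccc1.[Li+]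
F12 | step 6 | monovalent copper (R)-1-(4-benzyloxy-3,5-dimethoxyphenyl)prop-2-en-1-olate | COc1cc([C@H](O[Cu])C=C)cc(OC)c1OCc1ccccc1
F13 | step 2 | (S)-[1-(3,4-dimethoxyphenyl)prop-2-en-1-yloxy]triethylsilane | COc1ccc([C@@H](O[Si](CC)(CC)CC)C=C)cc1OC
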